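Ring A (C1–C5, C10; drimane numbering, ring B = C5–C10) is cut into a prenyl unit (C2–C3–C4 with both methyls) and a ring-B enone whose C10 carries the future C1 as a vinylic methyl. The key step is a Lewis-acid [3+3] annulation: the exocyclic γ-carbon C1 of a silyl dienol ether attacks the primary terminus C2 of prenyl bromide, and the tertiary cation generated at C4 is captured by the α-carbon C5, closing ring A with its quaternary gem-dimethyl centre. It exploits the 1,3-relationship of C1 and C5 across C10, the α,γ-ambident dienolate of a C6 ketone. That carbonyl is removed by a reductive 1,3-transposition which sets C10–H and the C5=C6 olefin.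

Key step: step 9

Remarks: the aryl sulfate is drawn, as in the target, as the neutral hydrogen sulfate (handled in practice as its salt; the acid form by brief cation exchange). (R)-5-Methylcyclohex-2-en-1-one (5) is assumed to be purchasable (otherwise a short known sequence from (R)-pulegone). Arene positions are primed: C1' bears the CH2, C2' the sulfate oxygen, C3' the formyl group, C4'/C5' the catechol.

Step 1
Reactants: 1 2,4,5-trihydroxybenzaldehyde
Product: 2 2,4,5-tris(benzyloxy)benzaldehyde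
Conditions: BnBr, K2CO3, DMF, 60 °C
Reagents that add atoms: benzyl bromide BrCc1ccccc1
Why: Williamson etherification of all three phenoxides gives a protection that is stable to base and organolithiums and is cleaved later by a Lewis acid.

Step 2
Reactants: 2 2,4,5-tris(benzyloxy)benzaldehyde
Product: 3 [2,4,5-tris(benzyloxy)phenyl]methanol
Conditions: NaBH4, MeOH–THF, 0 °C
Reagents that add atoms: none
Why: Borohydride reduction of an aryl aldehyde to the benzylic alcohol.

Step 3
Reactants: 3 [2,4,5-tris(benzyloxy)phenyl]methanol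
Product: 4 1-(bromomethyl)-2,4,5-tris(benzyloxy)benzene
Conditions: PBr3, Et2O, 0 °C; used at once
Reagents that add atoms: phosphorus tribromide BrP(Br)Br
Why: Bromide-for-hydroxyl exchange of an electron-rich benzylic alcohol through its phosphite ester, the labile bromide being carried on without storage.

Step 4
Reactants: 5 (R)-5-methylcyclohex-2-en-1-one; 4 1-(bromomethyl)-2,4,5-tris(benzyloxy)benzene
Product: 7 (5R,6S)-5-methyl-6-[2,4,5-tris(benzyloxy)benzyl]cyclohex-2-en-1-one, via lithium dienolate 6 (not isolated)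
Conditions: LiN(iPr)2, THF, −78 °C; then 4, −78 → −20 °C
Reagents that add atoms: none
Why: Kinetic α'-deprotonation gives the cross-conjugated lithium dienolate, whose SN2 benzylation at C6 should occur mainly trans to the C5 methyl (kinetic enolate alkylation; the C6 configuration is erased in step 5).

Step 5
Reactants: 7 (5R,6S)-5-methyl-6-[2,4,5-tris(benzyloxy)benzyl]cyclohex-2-en-1-one
Product: 9 (5R,6R)-5,6-dimethyl-6-[2,4,5-tris(benzyloxy)benzyl]cyclohex-2-en-1-one, via lithium dienolate 8 (not isolated)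
Conditions: LiN(iPr)2, THF, −78 °C; then MeI, DMPU, −78 → 0 °C
Reagents that add atoms: iodomethane CI
Why: In the tetrasubstituted α'-enolate the C5 methyl sits pseudoaxial to escape A(1,2) strain with the arylmethyl group, so iodomethane should enter anti to it and the new quaternary centre (C9 of the target) carries its methyl trans and its arylmethyl cis to the C5 methyl (diastereoselective enolate alkylation).

Step 6
Reactants: 9 (5R,6R)-5,6-dimethyl-6-[2,4,5-tris(benzyloxy)benzyl]cyclohex-2-en-1-one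
Product: 10 (5R,6R)-1,5,6-trimethyl-6-[2,4,5-tris(benzyloxy)benzyl]cyclohex-2-en-1-ol (both C1 epimers)
Conditions: MeLi, Et2O, −78 °C; H2O
Reagents that add atoms: methyllithium [Li]C
Why: 1,2-Addition of methyllithium to the enone carbonyl installs the carbon that becomes C1, the carbinol configuration being irrelevant because it is lost in step 7.

Step 7
Reactants: 10 (5R,6R)-1,5,6-trimethyl-6-[2,4,5-tris(benzyloxy)benzyl]cyclohex-2-en-1-ol
Product: 11 (4R,5R)-3,4,5-trimethyl-4-[2,4,5-tris(benzyloxy)benzyl]cyclohex-2-en-1-one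
Conditions: [C5H5NH][CrO3Cl] (pyridinium chlorochromate), CH2Cl2, rt
Reagents that add atoms: pyridinium chlorochromate [O-][Cr](=O)(=O)Cl.c1cc[nH+]cc1
Why: Oxidative 1,3-transposition of a tertiary allylic alcohol ([3,3]-shift of the chromate ester, then oxidation of the secondary chromate) should give the β-methyl enone without touching either stereocentre.

Step 8
Reactants: 11 (4R,5R)-3,4,5-trimethyl-4-[2,4,5-tris(benzyloxy)benzyl]cyclohex-2-en-1-one
Product: 12 tert-butyl{[(4R,5R)-4,5-dimethyl-3-methylidene-4-[2,4,5-tris(benzyloxy)benzyl]cyclohex-1-en-1-yl]oxy}dimethylsilane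
Conditions: TBSOTf, Et3N, CH2Cl2, 0 °C → rt
Reagents that add atoms: tert-butyldimethylsilyl triflate CC(C)(C)[Si](C)(C)OS(=O)(=O)C(F)(F)F
Why: Reversible soft enolization should give the through-conjugated (linear) silyl dienol ether, whose γ-terminus is the exocyclic methylene because the ring γ-carbon is quaternary.

Step 9
Reactants: 12 tert-butyl{[(4R,5R)-4,5-dimethyl-3-methylidene-4-[2,4,5-tris(benzyloxy)benzyl]cyclohex-1-en-1-yl]oxy}dimethylsilane; 13 1-bromo-3-methylbut-2-ene (prenyl bromide)
Product: 15 (3R,4R)-3,4,8,8-tetramethyl-4-[2,4,5-tris(benzyloxy)benzyl]-3,4,5,6,7,8-hexahydronaphthalen-1(2H)-one, via γ-prenyl enone 14 (not isolated)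
Conditions: SnCl4 (2.2 equiv), CH2Cl2, −78 → 0 °C
Reagents that add atoms: none
Why: Proposed new method: SnCl4 ionizes 13 to the prenyl cation, which the exocyclic γ-carbon C1 of dienol ether 12 attacks at its CH2 terminus (C1–C2) to give enone 14 with loss of the silyl group; the SnCl4-bound enone then enolizes toward C1 with release of HX, the side-chain olefin is protonated to the tertiary cation at C4, and the tin dienolate captures it through its α-carbon C5 (C4–C5), tautomerization restoring the C5=C10 enone. The closest known reaction types are the Lewis-acid γ-alkylation of silyl dienol ethers with allylic halides and the SnCl4-promoted cyclization of olefinic β-keto esters to 2-acyl-3,3-dimethylcyclohexanones, which have not been merged into one annulation on a simple enone dienolate. Ring A closes through a chair-like six-membered transition state, 6-endo with respect to the C5=C10 π bond and 6-enolexo with respect to the C5=C6 enolate bond; closure through C1 would need a cyclobutane. No stereocentre is created (C4 bears two methyls, C5 and C10 end sp2), so C8 and C9 pass through untouched. The step needs γ- over α-attack in the first bond formation and reaction at the primary terminus of the cation, secured by the unhindered exocyclic methylene of 12 and the steric bias of the prenyl cation, and it needs the dienol ether to outcompete the benzyloxy arene for the cation, secured by its much higher nucleophilicity and by one equivalent of 13 at −78 °C.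

Step 10
Reactants: 15 (3R,4R)-3,4,8,8-tetramethyl-4-[2,4,5-tris(benzyloxy)benzyl]-3,4,5,6,7,8-hexahydronaphthalen-1(2H)-one
Product: 16 4-methylbenzenesulfonylhydrazone of 15
Conditions: TsNHNH2, AcOH (cat.), EtOH, 70 °C
Reagents that add atoms: 4-methylbenzenesulfonohydrazide NNS(=O)(=O)c1ccc(C)cc1
Why: Acid-catalysed condensation of the conjugated ketone with tosylhydrazide (hydrazone formation), the sulfonamide nitrogen lying anti to the congested C5 side.

Step 11
Reactants: 16 4-methylbenzenesulfonylhydrazone of 15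
Product: 19 1,2,4-tris(benzyloxy)-5-{[(1R,2R,8aS)-1,2,5,5-tetramethyl-1,2,3,5,6,7,8,8a-octahydronaphthalen-1-yl]methyl}benzene, via borylated allylic tosylhydrazine 17 (not isolated), via allylic diazene 18 (not isolated)
Conditions: catecholborane, CHCl3, 0 °C; then NaOAc·3H2O, 60 °C
Reagents that add atoms: none
Why: Reductive 1,3-transposition of an enone tosylhydrazone: hydride should add to C6 on the face anti to the C8 methyl (as in hydride reductions of 5-substituted cyclohexenones), and after acetate-induced loss of sulfinate the allylic diazene passes its hydrogen suprafacially to C10 (retro-ene with loss of N2), so H-10 is set cis to the C8 methyl and the arylmethyl group while the olefin lands at C5=C6.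

Step 12
Reactants: 19 1,2,4-tris(benzyloxy)-5-{[(1R,2R,8aS)-1,2,5,5-tetramethyl-1,2,3,5,6,7,8,8a-octahydronaphthalen-1-yl]methyl}benzene
Product: 21 2,3,6-tris(benzyloxy)-5-{[(1R,2R,8aS)-1,2,5,5-tetramethyl-1,2,3,5,6,7,8,8a-octahydronaphthalen-1-yl]methyl}benzaldehyde, via aryllithium 20 (not isolated)
Conditions: n-BuLi, TMEDA, THF, −20 → 0 °C; then DMF, −78 °C → rt
Reagents that add atoms: N,N-dimethylformamide CN(C)C=O
Why: Directed ortho-metalation at C3', the only ring position flanked by two benzyloxy groups, followed by formylation of the aryllithium with DMF.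

Step 13
Reactants: 21 2,3,6-tris(benzyloxy)-5-{[(1R,2R,8aS)-1,2,5,5-tetramethyl-1,2,3,5,6,7,8,8a-octahydronaphthalen-1-yl]methyl}benzaldehyde
Product: 22 2,3,6-trihydroxy-5-{[(1R,2R,8aS)-1,2,5,5-tetramethyl-1,2,3,5,6,7,8,8a-octahydronaphthalen-1-yl]methyl}benzaldehyde
Conditions: BCl3, C6HMe5 (pentamethylbenzene), CH2Cl2, −78 °C; MeOH quench
Reagents that add atoms: none
Why: Lewis-acid debenzylation of aryl benzyl ethers with pentamethylbenzene as benzyl-cation scavenger, run at −78 °C so that the trisubstituted olefin beside the liberated C2' phenol is not protonated.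

Step 14
Reactants: 22 2,3,6-trihydroxy-5-{[(1R,2R,8aS)-1,2,5,5-tetramethyl-1,2,3,5,6,7,8,8a-octahydronaphthalen-1-yl]methyl}benzaldehyde
Product: 25 2-formyl-3,4-dihydroxy-6-{[(1R,2R,8aS)-1,2,5,5-tetramethyl-1,2,3,5,6,7,8,8a-octahydronaphthalen-1-yl]methyl}phenyl hydrogen sulfate, via cyclic phenylboronate 23 (not isolated), via boronate sulfate 24 (not isolated)
Conditions: PhB(OH)2, 4 Å molecular sieves, pyridine, rt; then SO3·pyridine, 50 °C; then H2O; Dowex 50W (H+ form), 0 °C
Reagents that add atoms: sulfur trioxide–pyridine complex [O-]S(=O)(=O)[n+]1ccccc1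
Why: The catechol is tied up in situ as its five-membered cyclic phenylboronate, the one remaining phenol (C2'–OH) is sulfated with SO3·pyridine, and water releases the catechol on work-up (phenol sulfation under transient boronate masking).

Compound list
1 | 2,4,5-trihydroxybenzaldehyde | O=Cc1cc(O)c(O)cc1O | starting material
2 | 2,4,5-tris(benzyloxy)benzaldehyde | O=Cc1cc(OCc2ccccc2)c(OCc2ccccc2)cc1OCc1ccccc1 | intermediate
3 | [2,4,5-tris(benzyloxy)phenyl]methanol | OCc1cc(OCc2ccccc2)c(OCc2ccccc2)cc1OCc1ccccc1 | intermediate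
4 | 1-(bromomethyl)-2,4,5-tris(benzyloxy)benzene | BrCc1cc(OCc2ccccc2)c(OCc2ccccc2)cc1OCc1ccccc1 | intermediate
5 | (R)-5-methylcyclohex-2-en-1-one | C[C@@H]1CC=CC(=O)C1 | starting material
6 | lithium dienolate of 5 (O–Li at C1, C1=C6) | C[C@@H]1CC=CC(O[Li])=C1 | intermediate (not isolated)
7 | (5R,6S)-5-methyl-6-[2,4,5-tris(benzyloxy)benzyl]cyclohex-2-en-1-one (trans epimer) | C[C@@H]1CC=CC(=O)[C@H]1Cc1cc(OCc2ccccc2)c(OCc2ccccc2)cc1OCc1ccccc1 | intermediate
8 | lithium dienolate of 7 | C[C@@H]1CC=CC(O[Li])=C1Cc1cc(OCc2ccccc2)c(OCc2ccccc2)cc1OCc1ccccc1 | intermediate (not isolated)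
9 | (5R,6R)-5,6-dimethyl-6-[2,4,5-tris(benzyloxy)benzyl]cyclohex-2-en-1-one (arylmethyl cis to the C5 methyl) | C[C@@H]1CC=CC(=O)[C@]1(C)Cc1cc(OCc2ccccc2)c(OCc2ccccc2)cc1OCc1ccccc1 | intermediate
10 | (5R,6R)-1,5,6-trimethyl-6-[2,4,5-tris(benzyloxy)benzyl]cyclohex-2-en-1-ol (C1 epimers) | C[C@@H]1CC=CC(C)(O)[C@]1(C)Cc1cc(OCc2ccccc2)c(OCc2ccccc2)cc1OCc1ccccc1 | intermediate
11 | (4R,5R)-3,4,5-trimethyl-4-[2,4,5-tris(benzyloxy)benzyl]cyclohex-2-en-1-one | C[C@@H]1CC(=O)C=C(C)[C@]1(C)Cc1cc(OCc2ccccc2)c(OCc2ccccc2)cc1OCc1ccccc1 | intermediate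
12 | tert-butyl{[(4R,5R)-4,5-dimethyl-3-methylidene-4-[2,4,5-tris(benzyloxy)benzyl]cyclohex-1-en-1-yl]oxy}dimethylsilane | C[C@@H]1CC(O[Si](C)(C)C(C)(C)C)=CC(=C)[C@]1(C)Cc1cc(OCc2ccccc2)c(OCc2ccccc2)cc1OCc1ccccc1 | intermediate
13 | 1-bromo-3-methylbut-2-ene (prenyl bromide) | CC(C)=CCBr | starting material
14 | (4R,5R)-4,5-dimethyl-3-(4-methylpent-3-en-1-yl)-4-[2,4,5-tris(benzyloxy)benzyl]cyclohex-2-en-1-one | C[C@@H]1CC(=O)C=C(CCC=C(C)C)[C@]1(C)Cc1cc(OCc2ccccc2)c(OCc2ccccc2)cc1OCc1ccccc1 | intermediate (not isolated)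
15 | (3R,4R)-3,4,8,8-tetramethyl-4-[2,4,5-tris(benzyloxy)benzyl]-3,4,5,6,7,8-hexahydronaphthalen-1(2H)-one | C[C@@H]1CC(=O)C2=C(CCCC2(C)C)[C@]1(C)Cc1cc(OCc2ccccc2)c(OCc2ccccc2)cc1OCc1ccccc1 | intermediate
16 | 4-methylbenzenesulfonylhydrazone of 15 (N–N anti to C5) | C[C@@H]1C/C(=N\NS(=O)(=O)c3ccc(C)cc3)C2=C(CCCC2(C)C)[C@]1(C)Cc1cc(OCc2ccccc2)c(OCc2ccccc2)cc1OCc1ccccc1 | intermediate
17 | N-boryl allylic tosylhydrazine (C6–N cis to the C8 methyl) | C[C@@H]1C[C@H](N(B3Oc4ccccc4O3)NS(=O)(=O)c3ccc(C)cc3)C2=C(CCCC2(C)C)[C@]1(C)Cc1cc(OCc2ccccc2)c(OCc2ccccc2)cc1OCc1ccccc1 | intermediate (not isolated)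
18 | allylic diazene (C6–N=NH cis to the C8 methyl) | C[C@@H]1C[C@H](N=N)C2=C(CCCC2(C)C)[C@]1(C)Cc1cc(OCc2ccccc2)c(OCc2ccccc2)cc1OCc1ccccc1 | intermediate (not isolated)
19 | 1,2,4-tris(benzyloxy)-5-{[(1R,2R,8aS)-1,2,5,5-tetramethyl-1,2,3,5,6,7,8,8a-octahydronaphthalen-1-yl]methyl}benzene | C[C@@H]1CC=C2[C@@H](CCCC2(C)C)[C@]1(C)Cc1cc(OCc2ccccc2)c(OCc2ccccc2)cc1OCc1ccccc1 | intermediate
20 | C3'-aryllithium of 19 | C[C@@H]1CC=C2[C@@H](CCCC2(C)C)[C@]1(C)Cc1cc(OCc2ccccc2)c(OCc2ccccc2)c([Li])c1OCc1ccccc1 | intermediate (not isolated)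
21 | 2,3,6-tris(benzyloxy)-5-{[(1R,2R,8aS)-1,2,5,5-tetramethyl-1,2,3,5,6,7,8,8a-octahydronaphthalen-1-yl]methyl}benzaldehyde | C[C@@H]1CC=C2[C@@H](CCCC2(C)C)[C@]1(C)Cc1cc(OCc2ccccc2)c(OCc2ccccc2)c(C=O)c1OCc1ccccc1 | intermediate
22 | 2,3,6-trihydroxy-5-{[(1R,2R,8aS)-1,2,5,5-tetramethyl-1,2,3,5,6,7,8,8a-octahydronaphthalen-1-yl]methyl}benzaldehyde | C[C@@H]1CC=C2[C@@H](CCCC2(C)C)[C@]1(C)Cc1cc(O)c(O)c(C=O)c1O | intermediate
23 | cyclic phenylboronate of the C4'/C5' catechol of 22 | C[C@@H]1CC=C2[C@@H](CCCC2(C)C)[C@]1(C)Cc1cc2OB(c3ccccc3)Oc2c(C=O)c1O | intermediate (not isolated)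
24 | pyridinium C2'-sulfate of boronate 23 | C[C@@H]1CC=C2[C@@H](CCCC2(C)C)[C@]1(C)Cc1cc2OB(c3ccccc3)Oc2c(C=O)c1OS(=O)(=O)[O-].c1cc[nH+]cc1 | intermediate (not isolated)
25 | 2-formyl-3,4-dihydroxy-6-{[(1R,2R,8aS)-1,2,5,5-tetramethyl-1,2,3,5,6,7,8,8a-octahydronaphthalen-1-yl]methyl}phenyl hydrogen sulfate | C[C@@H]1CC=C2[C@@H](CCCC2(C)C)[C@]1(C)Cc1cc(O)c(O)c(C=O)c1OS(=O)(=O)O | target

Total step count: 14
Longest linear sequence: 14 steps (steps 1–14 from 1; 11 steps from enone 5)

Steps most likely to fail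

Step 9 (Proposed new method). What may go wrong: α- instead of γ-attack in the first alkylation, Friedel–Crafts prenylation or loss of benzyl ethers on the arene, or the tertiary cation being lost to elimination or chloride capture before the enone α-carbon closes the ring. Fallback, with the two bonds made one at a time by known reactions: it sets out from 12. ZnBr2-catalysed γ-prenylation with 13 (CH2Cl2, −20 °C) is stopped at the γ-prenyl enone 14, which is isolated. HCl in CH2Cl2 at −30 °C adds across the side-chain olefin to give the tertiary chloride F1, and TBSOTf/Et3N gives the linear dienol ether F2. TiCl4 (CH2Cl2, −78 → −40 °C) then effects intramolecular α-tert-alkylation of the silyl enol ether at C5 to give the β,γ-unsaturated ketone F3. DBU moves the double bond into conjugation and the fallback comes back to the route at 15.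

Step 11. What may go wrong: poor facial selectivity in hydride delivery to the hindered C6 hydrazone carbon (C10 epimers), sluggish reduction, or competing 1,4-reduction. Fallback through isolable alcohols whose configuration can be checked: it sets out from 15. Luche reduction (NaBH4, CeCl3·7H2O, MeOH, −78 °C) gives the allylic alcohol F4 with the hydroxyl cis to the C8 methyl. Mitsunobu inversion with 4-nitrobenzoic acid (PPh3, DIAD) gives the ester F5, and K2CO3/MeOH gives the epimeric alcohol F6. A second Mitsunobu reaction with 2-nitrobenzenesulfonylhydrazide (PPh3, DEAD, −30 °C) gives the sulfonylhydrazine F7 with nitrogen again cis to the C8 methyl. On warming it loses sulfinic acid to the same allylic diazene 18, and the fallback comes back to the route at 19.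

Step 14. What may go wrong: incomplete chemoselectivity if the boronate opens under the sulfation conditions (sulfation of a catechol oxygen), or hydrolysis of the aryl sulfate during acidification. Fallback with an isolable covalent catechol protection: it sets out from 22. 1,1'-Carbonyldiimidazole (THF, 0 °C) should close the five-membered cyclic carbonate F8 on the catechol. SO3·pyridine then sulfates the remaining phenol to the carbonate sulfate F9, and aqueous NaHCO3–MeOH cleaves the carbonate, returning to the route at 25.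

Further compounds
F1 | step 9 | (4R,5R)-3-(4-chloro-4-methylpentyl)-4,5-dimethyl-4-[2,4,5-tris(benzyloxy)benzyl]cyclohex-2-en-1-one | C[C@@H]1CC(=O)C=C(CCCC(C)(C)Cl)[C@]1(C)Cc1cc(OCc2ccccc2)c(OCc2ccccc2)cc1OCc1ccccc1
F2 | step 9 | linear tert-butyldimethylsilyl dienol ether of F1 (side chain cis to C5 across the exocyclic double bond) | C[C@@H]1CC(O[Si](C)(C)C(C)(C)C)=C/C(=C\CCC(C)(C)Cl)[C@]1(C)Cc1cc(OCc2ccccc2)c(OCc2ccccc2)cc1OCc1ccccc1
F3 | step 9 | (3R,4R)-3,4,8,8-tetramethyl-4-[2,4,5-tris(benzyloxy)benzyl]-3,4,6,7,8,8a-hexahydronaphthalen-1(2H)-one (β,γ-unsaturated isomer of 15, C8a epimers) | C[C@@H]1CC(=O)C2C(=CCCC2(C)C)[C@]1(C)Cc1cc(OCc2ccccc2)c(OCc2ccccc2)cc1OCc1ccccc1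
F4 | step 11 | allylic alcohol from 15 (C1 hydroxyl cis to the C3 methyl, naphthalenone numbering) | C[C@@H]1C[C@H](O)C2=C(CCCC2(C)C)[C@]1(C)Cc1cc(OCc2ccccc2)c(OCc2ccccc2)cc1OCc1ccccc1
F5 | step 11 | 4-nitrobenzoate of the inverted alcohol | C[C@@H]1C[C@@H](OC(=O)c3ccc(cc3)[N+](=O)[O-])C2=C(CCCC2(C)C)[C@]1(C)Cc1cc(OCc2ccccc2)c(OCc2ccccc2)cc1OCc1ccccc1
F6 | step 11 | epimeric allylic alcohol (hydroxyl trans to the C3 methyl) | C[C@@H]1C[C@@H](O)C2=C(CCCC2(C)C)[C@]1(C)Cc1cc(OCc2ccccc2)c(OCc2ccccc2)cc1OCc1ccccc1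
F7 | step 11 | N-allyl-N-(2-nitrophenylsulfonyl)hydrazine (nitrogen cis to the C3 methyl) | C[C@@H]1C[C@H](N(N)S(=O)(=O)c3ccccc3[N+](=O)[O-])C2=C(CCCC2(C)C)[C@]1(C)Cc1cc(OCc2ccccc2)c(OCc2ccccc2)cc1OCc1ccccc1
F8 | step 14 | cyclic carbonate of the C4'/C5' catechol of 22 | C[C@@H]1CC=C2[C@@H](CCCC2(C)C)[C@]1(C)Cc1cc2OC(=O)Oc2c(C=O)c1O
F9 | step 14 | C2'-hydrogen sulfate of carbonate F8 | C[C@@H]1CC=C2[C@@H](CCCC2(C)C)[C@]1(C)Cc1cc2OC(=O)Oc2c(C=O)c1OS(=O)(=O)O
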